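**Retrosynthetic overview**
1. Target 7 ⇐ 6 by acetylation of the only secondary hydroxyl (C2).
2. 6 ⇐ 5 by one Mitsunobu operation that benzoylates the CH2OH and inverts C3 with benzoate, giving the 2,3-trans pattern that nature is thought to get from an arene oxide.
3. 5 ⇐ vinyl epoxide 4 ⇐ triol 3: epoxidation of C1=C6 of the dihydroarene and anti opening at C6 by benzoate in one flask, as in the presumed route through 1,6-epoxides of the senepoxide/pipoxide type.
4. 3 ⇐ 2 ⇐ ethyl benzoate 1 by enzymatic dearomatising cis-dihydroxylation, then ester reduction.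
5. Ring order: the carbocycle is the benzene ring of 1 and is never built; the only ring formed is the C1–C6 oxirane of 4, opened in the same pot.

Assumption: ring atoms are numbered C1 (quaternary carbinol carbon bearing CH2OBz), C2 (OAc), C3 (OBz), C4=C5, C6 (OBz), so the target is (1R,2S,3R,6S); in step 1 the cells, enzyme and NADH are treated as catalytic.

**Step 1**
Reactants: 1 ethyl benzoate
Product: 2 ethyl (5S,6R)-5,6-dihydroxycyclohexa-1,3-diene-1-carboxylate
Conditions: E. coli JM109(pDTG601A) whole cells (toluene dioxygenase), glucose feed, O2, pH 6.8 buffer, 35 °C; EtOAc extraction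
Reagents that add atoms: dioxygen, O=O
Why: Rieske-dioxygenase cis-dihydroxylation (whole-cell arene dearomatisation, known for benzoate esters) adds O2 across the ortho/meta bond from one face only, which sets both carbinol centres (5S,6R, essentially enantiopure) and leaves the diene needed for the later epoxidation.

**Step 2**
Reactants: 2 ethyl (5S,6R)-5,6-dihydroxycyclohexa-1,3-diene-1-carboxylate
Product: 3 (1S,2R)-3-(hydroxymethyl)cyclohexa-3,5-diene-1,2-diol
Conditions: DIBAL-H (5 equiv), THF, −78 → −20 °C; aq. Rochelle salt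
Reagents that add atoms: none
Why: DIBAL-H 1,2-reduction of the dienoate ester (the two hydroxyls are first converted to aluminium alkoxides) gives the primary dienylic alcohol without touching the stereocentres, and the cold, non-acidic work-up avoids dehydrative aromatisation of the cis-dihydrodiol.

**Step 3**
Reactants: 3 (1S,2R)-3-(hydroxymethyl)cyclohexa-3,5-diene-1,2-diol
Product: 5 (1S,4S,5S,6S)-4,5,6-trihydroxy-6-(hydroxymethyl)cyclohex-2-en-1-yl benzoate, via epoxy triol 4 (not isolated)
Conditions: Ti(OiPr)4 (2.2 equiv), D-(−)-DIPT (2.6 equiv), TBHP (1.1 equiv, anhydrous), 4 Å MS, CH2Cl2, −25 °C; then PhCO2H (2 equiv), −25 → 0 °C; aq. tartaric acid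
Reagents that add atoms: tert-butyl hydroperoxide, CC(C)(C)OO; benzoic acid, OC(=O)c1ccccc1
Why: Katsuki–Sharpless asymmetric epoxidation is chemoselective for the alkene of the primary allylic alcohol (C1=C6) and with D-(−)-tartrate delivers oxygen to the face carrying the C2–OH, setting C1 and C6 of vinyl epoxide 4, after which titanium-mediated C-3 opening of the 2,3-epoxy alcohol (Caron–Sharpless) by benzoic acid, added only once the acid-sensitive diene is consumed, proceeds by SN2 attack at the allylic carbon C6 with inversion to give the trans 1-OH/6-OBz pair.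

**Step 4**
Reactants: 5 (1S,4S,5S,6S)-4,5,6-trihydroxy-6-(hydroxymethyl)cyclohex-2-en-1-yl benzoate
Product: 6 [(1S,2S,3R,6S)-3,6-bis(benzoyloxy)-1,2-dihydroxycyclohex-4-en-1-yl]methyl benzoate
Conditions: PhCO2H (2.5 equiv), PPh3 (2.5 equiv), DIAD (2.5 equiv, added last), THF, 0 °C → rt
Reagents that add atoms: benzoic acid, OC(=O)c1ccccc1
Why: Double Mitsunobu esterification benzoylates the primary hydroxyl and displaces the allylic C3 hydroxyl, the only secondary carbinol activated for SN2, with inversion (C3–O becomes trans to C2–O), while the neopentyl-type C2–OH and the tertiary C1–OH stay free and the absence of a neighbouring ester at C2 excludes retention through an acyloxonium ion.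

**Step 5**
Reactants: 6 [(1S,2S,3R,6S)-3,6-bis(benzoyloxy)-1,2-dihydroxycyclohex-4-en-1-yl]methyl benzoate
Product: 7 [(1R,2S,3R,6S)-2-acetoxy-3,6-bis(benzoyloxy)-1-hydroxycyclohex-4-en-1-yl]methyl benzoate (target)
Conditions: Ac2O (1.5 equiv), pyridine, 0 °C → rt (no DMAP)
Reagents that add atoms: acetic anhydride, CC(=O)OC(C)=O
Why: Chemoselective acylation of a secondary over a tertiary alcohol (Ac2O/pyridine) esterifies the C2 hydroxyl only and changes no stereocentre.

**Compound list**
1 | ethyl benzoate | CCOC(=O)c1ccccc1 | starting material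
2 | ethyl (5S,6R)-5,6-dihydroxycyclohexa-1,3-diene-1-carboxylate | O[C@H]1[C@@H](O)C=CC=C1C(=O)OCC | intermediate
3 | (1S,2R)-3-(hydroxymethyl)cyclohexa-3,5-diene-1,2-diol | O[C@H]1[C@@H](O)C=CC=C1CO | intermediate
4 | (1S,2S,3S,6R)-1-(hydroxymethyl)-7-oxabicyclo[4.1.0]hept-4-ene-2,3-diol (epoxy triol, not isolated) | O[C@H]1[C@@H](O)C=C[C@H]2O[C@@]12CO | intermediate
5 | (1S,4S,5S,6S)-4,5,6-trihydroxy-6-(hydroxymethyl)cyclohex-2-en-1-yl benzoate | O[C@H]1[C@@H](O)C=C[C@H](OC(=O)c2ccccc2)[C@]1(O)CO | intermediate
6 | [(1S,2S,3R,6S)-3,6-bis(benzoyloxy)-1,2-dihydroxycyclohex-4-en-1-yl]methyl benzoate | O[C@H]1[C@H](OC(=O)c2ccccc2)C=C[C@H](OC(=O)c2ccccc2)[C@]1(O)COC(=O)c1ccccc1 | intermediate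
7 | [(1R,2S,3R,6S)-2-acetoxy-3,6-bis(benzoyloxy)-1-hydroxycyclohex-4-en-1-yl]methyl benzoate | CC(=O)O[C@H]1[C@H](OC(=O)c2ccccc2)C=C[C@H](OC(=O)c2ccccc2)[C@]1(O)COC(=O)c1ccccc1 | target

**Total step count:** 5
**Longest linear sequence:** 5 (fully linear from ethyl benzoate)

**Steps most likely to fail**

Step 3 (one-pot epoxidation and benzoate opening on the unprotected triol). The free cis-diol can bind titanium and disturb the tartrate complex, the vinyl epoxide may be opened by isopropoxide, and the C6 benzoate can migrate to the primary oxygen. The fallback sets out from 3 and comes back at 5. It replaces reagent control by substrate-directed vanadium catalysis (VO(acac)2 3 mol %, TBHP, CH2Cl2, 0 °C), in which both the primary and the C2 allylic hydroxyl steer the peroxide to C1=C6 on the C2–OH face. Epoxy triol 4 is then isolated and opened in a separate flask by a purely nucleophilic SN2 reaction at C6 with tetrabutylammonium benzoate/benzoic acid in MeCN at 40 °C. No new compound is made.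

Step 4 (double Mitsunobu on a tetraol). The neopentyl-type primary carbinol may react slowly or close to a spiro-epoxide, and SN2′ attack at C5 or reaction at C2 could compete. The fallback sets out from 5 and comes back at 6. The primary hydroxyl is first acylated by ordinary nucleophilic acyl substitution (BzCl 1.05 equiv, 2,4,6-collidine, CH2Cl2, −40 °C) to give [(1S,2S,3S,6S)-6-(benzoyloxy)-1,2,3-trihydroxycyclohex-4-en-1-yl]methyl benzoate F1. A single Mitsunobu inversion (PhCO2H, PPh3, DIAD, THF) at the allylic C3 carbinol then gives 6.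

Step 2 (hydride reduction of an unprotected, aromatisation-prone dihydrodiol). Aluminium Lewis acidity or the work-up may dehydrate the diene diol to a phenol, and the triol is very water-soluble. The fallback sets out from 2 and comes back at 3. Both hydroxyls are masked (TESCl, imidazole, DMF, 0 °C) to give ethyl (5S,6R)-5,6-bis(triethylsilyloxy)cyclohexa-1,3-diene-1-carboxylate F2. Reduction with DIBAL-H (2.2 equiv, CH2Cl2, −78 °C) gives [(5S,6R)-5,6-bis(triethylsilyloxy)cyclohexa-1,3-dien-1-yl]methanol F3, and TBAF (THF, 0 °C) removes the silyl groups to give 3.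

**Further compounds**
F0 | step 3 | none | none
F1 | step 4 | [(1S,2S,3S,6S)-6-(benzoyloxy)-1,2,3-trihydroxycyclohex-4-en-1-yl]methyl benzoate | O[C@H]1[C@@H](O)C=C[C@H](OC(=O)c2ccccc2)[C@]1(O)COC(=O)c1ccccc1
F2 | step 2 | ethyl (5S,6R)-5,6-bis(triethylsilyloxy)cyclohexa-1,3-diene-1-carboxylate | CC[Si](CC)(CC)O[C@H]1[C@@H](O[Si](CC)(CC)CC)C=CC=C1C(=O)OCC
F3 | step 2 | [(5S,6R)-5,6-bis(triethylsilyloxy)cyclohexa-1,3-dien-1-yl]methanol | CC[Si](CC)(CC)O[C@H]1[C@@H](O[Si](CC)(CC)CC)C=CC=C1CO
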